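**Strategy**

1. Numbering used throughout: cyclopentane C1–C2–C3(OH)–C4(Me2)–C5(OH); cycloheptanone C5–C6–C7–C8(Me)–C9(Me, C11–C12–butenolide)–C10(=O)–C1. The target is (1S,3S,5S,8R,9R).
2. Enabling feature: the ring-fusion bond C1–C5 links the carbon alpha to the C10 ketone with the tertiary carbinol carbon, so the bond shared by the five- and the seven-membered ring is the C–C bond of a beta-hydroxy ketone. Cutting it opens both rings to a cyclodecane-5,10-dione; bonding C5 to C10 in thought contracts that ring to a cyclohexane-1,2-diol that already carries C8 and C9.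
3. Cuts, in retrosynthetic order: C12–C13 (butenolide), C1–C5 (transannular aldol), C2–C3 with C5–C10 restored (retro-oxy-Cope), C4–CH3, C5–C4 and C10–C1 (two alkenyl additions to a masked 1,2-dione), C9–CH3, C8–CH3, C9–C11.
4. Forward: ring B is bought as cyclohexenone (C5 to C10), expanded from six to ten members by an anionic oxy-Cope rearrangement, and then closed across by one Mukaiyama-type aldol that makes the five- and the seven-membered ring together. The preformed butenolide is coupled last.
5. Stereochemistry: C8 from a ligand-controlled copper-catalysed conjugate addition; C9 from enolate methylation anti to the C8 methyl; C5 and C1 from the transannular aldol under control of C8 and C9 (C1 can be equilibrated); C3 from a CBS reduction after the centre made in the Cope step has been erased by oxidation.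

Key step: step 15

Remark: in step 3 the phosphoramidite enantiomer is the one whose sense of induction gives the (3R) adduct; its descriptor is to be fixed from its behaviour with 2-methylcyclohex-2-en-1-one, and both enantiomers are available.

**Route**

Step 1
Reactants: 1 cyclohex-2-en-1-one
Product: 2 2-iodocyclohex-2-en-1-one
Conditions: I2, pyridine, CH2Cl2, 0 °C to rt
Reagents that add atoms: iodine, II
Why: Alpha-iodination of an enone by pyridine conjugate addition, iodination of the enolate and elimination is reliable on cyclohexenone and creates no stereocentre.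

Step 2
Reactants: 2 2-iodocyclohex-2-en-1-one; 3 allyltributylstannane
Product: 4 2-allylcyclohex-2-en-1-one
Conditions: Pd(PPh3)4 (5 mol%, zerovalent palladium), CuI (10 mol%), DMF, 50 °C
Reagents that add atoms: none
Why: Stille coupling of an alpha-iodoenone with an allylstannane, with CuI speeding transmetalation, forms the C9–C11 bond and leaves the enone intact.

Step 3
Reactants: 4 2-allylcyclohex-2-en-1-one
Product: 6 trimethylsilyl enol ether of (3R)-2-allyl-3-methylcyclohexanone, via dimethylaluminium enolate 5 (not isolated)
Conditions: AlMe3, Cu(O2CC4H3S) (copper thiophene-2-carboxylate, monovalent copper, 2 mol%), BINOL/bis(1-phenylethyl)amine phosphoramidite (4 mol%), Et2O, −30 °C; then TMSOTf, THF, −30 to 0 °C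
Reagents that add atoms: trimethylaluminium, C[Al](C)C; trimethylsilyl triflate, C[Si](C)(C)OS(=O)(=O)C(F)(F)F
Why: Copper-catalysed asymmetric conjugate addition of trimethylaluminium to an alpha-substituted cyclohexenone sets C8 (3R in this ring) under ligand control, and O-silylation fixes the aluminium enolate regiospecifically.

Step 4
Reactants: 6 trimethylsilyl enol ether of (3R)-2-allyl-3-methylcyclohexanone
Product: 8 (2R,3R)-2-allyl-2,3-dimethylcyclohexan-1-one, via lithium enolate 7 (not isolated)
Conditions: MeLi, THF, 0 °C; then MeI, DMPU, −78 to 0 °C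
Reagents that add atoms: iodomethane, CI
Why: Regiospecific enolate generation from the silyl enol ether and enolate C-alkylation, in which the C8 methyl sits pseudoaxial to avoid the C9 allyl group and iodomethane enters on the opposite face, so the allyl chain ends cis to the C8 methyl and C9 is (R).

Step 5
Reactants: 8 (2R,3R)-2-allyl-2,3-dimethylcyclohexan-1-one
Product: 9 (5R,6R)-6-allyl-2-hydroxy-5,6-dimethylcyclohex-2-en-1-one
Conditions: KOtBu, O2 (1 atm), t-BuOH–DME, 0 °C to rt; dilute HCl
Reagents that add atoms: dioxygen, O=O
Why: Base-promoted autoxidation of a ketone enolate (oxygenation at the only enolisable carbon, C5, then Kornblum–DeLaMare-type loss of water from the hydroperoxide) gives the 1,2-dione, which can enolise in one direction only because C9 is quaternary.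

Step 6
Reactants: 9 (5R,6R)-6-allyl-2-hydroxy-5,6-dimethylcyclohex-2-en-1-one
Product: 10 (5R,6R)-6-allyl-2-methoxy-5,6-dimethylcyclohex-2-en-1-one
Conditions: Me2SO4, K2CO3, acetone, reflux
Reagents that add atoms: dimethyl sulfate, COS(=O)(=O)OC
Why: Williamson-type O-methylation of the acidic enol hydroxyl masks C5 as a methyl enol ether and leaves C10 as the only free carbonyl.

Step 7
Reactants: 10 (5R,6R)-6-allyl-2-methoxy-5,6-dimethylcyclohex-2-en-1-one; 11 vinylmagnesium bromide
Product: 12 (5R,6R)-6-allyl-2-methoxy-5,6-dimethyl-1-vinylcyclohex-2-en-1-ol (both C1 epimers)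
Conditions: THF, 0 °C to rt; aq. NH4Cl
Reagents that add atoms: none
Why: Grignard 1,2-addition to a carbonyl that cannot enolise (C9 quaternary, C5 sp2) brings in C1 and C2; the new carbinol centre is left uncontrolled because it becomes sp2 again in step 14.

Step 8
Reactants: 12 (5R,6R)-6-allyl-2-methoxy-5,6-dimethyl-1-vinylcyclohex-2-en-1-ol
Product: 13 methyl ether of 12
Conditions: KH, THF, 0 °C; then MeI, 0 °C to rt
Reagents that add atoms: iodomethane, CI
Why: Williamson etherification of the hindered tertiary potassium alkoxide with the smallest electrophile; a methyl ether is chosen because, unlike a silyl ether, it cannot migrate to the neighbouring alkoxide generated in step 14.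

Step 9
Reactants: 13 methyl ether of 12
Product: 14 (3R,4R)-3-allyl-2-methoxy-3,4-dimethyl-2-vinylcyclohexan-1-one (both C2 epimers)
Conditions: oxalic acid (cat.), THF–H2O, 0 °C to rt
Reagents that add atoms: water, O
Why: Mild acid hydrolysis of a methyl enol ether (C-protonation, hydration of the oxocarbenium ion, loss of methanol) frees the C5 ketone with an acid too weak to ionise the tertiary allylic ether.

Step 10
Reactants: 15 allyl bromide
Product: 16 allyl 4-methoxybenzyl ether
Conditions: 4-methoxybenzyl alcohol, NaH, THF, 0 °C; then 15, Bu4NI (cat.), rt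
Reagents that add atoms: 4-methoxybenzyl alcohol, COc1ccc(CO)cc1
Why: Williamson ether synthesis with a reactive allylic bromide.

Step 11
Reactants: 16 allyl 4-methoxybenzyl ether
Product: 17 (Z)-1-(4-methoxybenzyloxy)prop-1-ene
Conditions: KOtBu (0.3 equiv), DMSO, rt
Reagents that add atoms: none
Why: Base-mediated allyl-to-propenyl ether isomerisation runs through the potassium-chelated cis allyl anion and should give the Z enol ether.

Step 12
Reactants: 17 (Z)-1-(4-methoxybenzyloxy)prop-1-ene
Product: 19 (Z)-2-bromo-1-(4-methoxybenzyloxy)prop-1-ene, via 1,2-dibromide 18 (not isolated)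
Conditions: Br2 (1.0 equiv), CH2Cl2, −78 °C; then DBU, −78 °C to rt
Reagents that add atoms: bromine, BrBr
Why: Bromination–dehydrobromination of an enol ether: anti addition of bromine to the Z alkene and anti E2 loss of HBr (hydrogen from C2, bromide from C1) leave bromine cis to the ether oxygen, and the enol ether reacts with bromine far faster than the anisyl ring at −78 °C.

Step 13
Reactants: 19 (Z)-2-bromo-1-(4-methoxybenzyloxy)prop-1-ene; 14 (3R,4R)-3-allyl-2-methoxy-3,4-dimethyl-2-vinylcyclohexan-1-one
Product: 21 1,2-dialkenyl carbinol (C5 and C10 epimers), via alkenyllithium 20 (not isolated)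
Conditions: 19, t-BuLi (2 equiv), Et2O, −78 °C; then 14 in THF, −78 °C; aq. NH4Cl
Reagents that add atoms: none
Why: Bromine–lithium exchange with retention gives an alkenyllithium whose lithium is cis to oxygen, so no anti-periplanar beta-elimination can occur, and its 1,2-addition to the C5 ketone is helped by chelation to the alpha-methoxy group; the new carbinol centre is erased in step 14.

Step 14
Reactants: 21 1,2-dialkenyl carbinol
Product: 24 ten-membered keto enol ether, via potassium alkoxide 22 (not isolated), via potassium enolate 23 (not isolated)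
Conditions: KHMDS (1.05 equiv), 18-crown-6, THF, −78 to 0 °C; then MeI, −78 °C
Reagents that add atoms: iodomethane, CI
Why: Anionic oxy-Cope rearrangement of the 1,2-dialkenyl alkoxide (helped by the ether oxygen on the breaking C5–C10 bond) forms C2–C3 and expands the cyclohexane to the cyclodecane; it delivers C10 only as the enol ether towards C1 and C5 only as the enolate towards C4, which is C-methylated cold before the beta-alkoxide can leave, and the C3 centre and enol ether geometry are left uncontrolled because neither survives.

Step 15
Reactants: 24 ten-membered keto enol ether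
Product: 25 trans-fused hydroxy-hydroazulenone with C9 allyl group and C3 4-methoxybenzyl ether (both C3 epimers)
Conditions: BF3·OEt2 (1.5 equiv), CH2Cl2, −78 °C; aq. NaHCO3; then DBU (cat.), toluene, rt (C1 equilibration)
Reagents that add atoms: water, O
Why: BF3 activates the C5 ketone and the enol ether carbon C1 adds to it across the ten-membered ring; the C10 oxocarbenium ion so formed is hydrolysed to the ketone on work-up with loss of methanol. The closest known reaction is the Mukaiyama-type aldol addition of an alkyl enol ether to a Lewis-acid-activated carbonyl, run here transannularly like the base-mediated closure of cyclodecane-1,6-diones to 1-hydroxybicyclo[5.3.0]decan-2-ones. The one new bond C1–C5 closes the cyclopentane (C1 to C5) in a 5-(enolexo)-exo-trig mode and, in the same event, the cycloheptanone (C5 to C10 and C1) in a 7-(enolendo)-exo-trig mode. C5 is set by the resident C8 and C9 centres: closure through the chair-like seven-membered array with the C8 methyl equatorial should bring C1 onto the carbonyl face that leaves the hydroxyl syn to the C9 chain, and C1, formed in the same event and alpha to the C10 ketone, is relaxed by the DBU treatment to the trans-fused ketol in which the C5 hydroxyl is hydrogen-bonded to the C10 carbonyl. The step needs regioselectivity (C1 to C5, not C6 to C10), and 24 has it built in: only C10 is present as an enol derivative, and the C5 ketone has no hydrogen at C4, so it can neither enolise that way nor lose the C3 ether. A monodentate Lewis acid is used so that the C3 ether, whose configuration is uncontrolled, cannot chelate to the C5 carbonyl and steer the face.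

Step 16
Reactants: 25 trans-fused hydroxy-hydroazulenone
Product: 26 aldehyde (C9 chain CH2CHO)
Conditions: OsO4 (2 mol%), NaIO4, 2,6-lutidine, dioxane–H2O, rt
Reagents that add atoms: sodium periodate, [Na+].[O-]I(=O)(=O)=O; osmium tetroxide (catalytic oxygen carrier), O=[Os](=O)(=O)=O
Why: Lemieux–Johnson oxidation cleaves the only alkene, removing the surplus carbon of the allyl group, and the lutidine buffer protects the ketol and the benzyl ether.

Step 17
Reactants: 26 aldehyde
Product: 27 primary alcohol (C9 chain CH2CH2OH)
Conditions: NaBH4, MeOH–CH2Cl2, −78 to −40 °C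
Reagents that add atoms: none
Why: Chemoselective borohydride reduction of an aldehyde in the presence of the C10 ketone, which lies between a quaternary and a tertiary carbon and should not react in the cold.

Step 18
Reactants: 27 primary alcohol
Product: 28 primary iodide (C9 chain CH2CH2I)
Conditions: I2, PPh3, imidazole, CH2Cl2, 0 °C
Reagents that add atoms: iodine, II
Why: Appel-type iodination (alkoxyphosphonium formation and SN2 displacement by iodide) acts only on the primary hydroxyl; the tertiary C5 hydroxyl is too hindered to be activated.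

Step 19
Reactants: 28 primary iodide
Product: 29 iodo diol (both C3 epimers)
Conditions: DDQ, CH2Cl2–pH 7 buffer (10:1), 0 °C
Reagents that add atoms: none
Why: Oxidative cleavage of the 4-methoxybenzyl ether by DDQ (hydride abstraction and hydrolysis of the oxocarbenium ion in the wet medium, which also disfavours acetal formation with the C5 hydroxyl) frees the C3 hydroxyl without touching iodide or ketone.

Step 20
Reactants: 29 iodo diol
Product: 30 C3,C10-diketone with C5 hydroxyl and iodoethyl chain
Conditions: Dess–Martin periodinane, NaHCO3, CH2Cl2, rt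
Reagents that add atoms: none
Why: Dess–Martin oxidation of the secondary alcohol converges both C3 epimers to one ketone; the tertiary hydroxyl cannot be oxidised and the buffered, non-basic medium avoids retro-aldol cleavage.

Step 21
Reactants: 30 C3,C10-diketone
Product: 31 (3S)-iodo diol ketone
Conditions: (R)-2-methyl-CBS-oxazaborolidine (0.3 equiv), BH3·SMe2, THF, −20 °C; MeOH
Reagents that add atoms: none
Why: Corey–Bakshi–Shibata reduction, in which the (R)-oxazaborolidine tells the quaternary C4 flank from the C2 methylene and delivers hydride to the C3 face syn to the C5 oxygen to give the (3S) alcohol trans to the C5 hydroxyl; the alkoxyborane formed from the free C5 hydroxyl can only deliver hydride to that same face, and the C10 cycloheptanone between a quaternary and a tertiary carbon should react far more slowly.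

Step 22
Reactants: 31 (3S)-iodo diol ketone; 32 4-bromofuran-2(5H)-one
Product: 33 target, (1S,3S,5S,8R,9R)
Conditions: NiBr2·glyme (10 mol%, divalent nickel), 4,4'-di-tert-butyl-2,2'-bipyridine (10 mol%), Zn powder (2 equiv), DMA, rt
Reagents that add atoms: none
Why: Nickel-catalysed reductive cross-electrophile coupling of a primary alkyl iodide with an alkenyl bromide (oxidative addition of the bromobutenolide to zerovalent nickel, capture of the alkyl radical, reductive elimination) forms C12–C13 under conditions that tolerate free hydroxyls and the ketone and touch no stereocentre.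

**Compound list**

1 | cyclohex-2-en-1-one | O=C1C=CCCC1 | starting material
2 | 2-iodocyclohex-2-en-1-one | O=C1C(I)=CCCC1 | intermediate
3 | allyltributylstannane | C=CC[Sn](CCCC)(CCCC)CCCC | starting material
4 | 2-allylcyclohex-2-en-1-one | C=CCC1=CCCCC1=O | intermediate
5 | dimethylaluminium (3R)-2-allyl-3-methylcyclohex-1-en-1-olate | C[C@@H]1CCCC(O[Al](C)C)=C1CC=C | intermediate
6 | trimethyl{[(3R)-2-allyl-3-methylcyclohex-1-en-1-yl]oxy}silane | C[C@@H]1CCCC(O[Si](C)(C)C)=C1CC=C | intermediate
7 | lithium (3R)-2-allyl-3-methylcyclohex-1-en-1-olate | C[C@@H]1CCCC(O[Li])=C1CC=C | intermediate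
8 | (2R,3R)-2-allyl-2,3-dimethylcyclohexan-1-one (allyl cis to the C3 methyl) | C[C@@H]1CCCC(=O)[C@]1(C)CC=C | intermediate
9 | (5R,6R)-6-allyl-2-hydroxy-5,6-dimethylcyclohex-2-en-1-one | C[C@@H]1CC=C(O)C(=O)[C@]1(C)CC=C | intermediate
10 | (5R,6R)-6-allyl-2-methoxy-5,6-dimethylcyclohex-2-en-1-one | C[C@@H]1CC=C(OC)C(=O)[C@]1(C)CC=C | intermediate
11 | vinylmagnesium bromide | C=C[Mg]Br | starting material
12 | (5R,6R)-6-allyl-2-methoxy-5,6-dimethyl-1-vinylcyclohex-2-en-1-ol, both C1 epimers | C[C@@H]1CC=C(OC)C(O)(C=C)[C@]1(C)CC=C | intermediate
13 | (5R,6R)-6-allyl-1,2-dimethoxy-5,6-dimethyl-1-vinylcyclohex-2-ene (numbering of 12), both C1 epimers | C[C@@H]1CC=C(OC)C(OC)(C=C)[C@]1(C)CC=C | intermediate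
14 | (3R,4R)-3-allyl-2-methoxy-3,4-dimethyl-2-vinylcyclohexan-1-one, both C2 epimers | C[C@@H]1CCC(=O)C(OC)(C=C)[C@]1(C)CC=C | intermediate
15 | allyl bromide | C=CCBr | starting material
16 | allyl 4-methoxybenzyl ether | C=CCOCc1ccc(OC)cc1 | intermediate
17 | (Z)-1-(4-methoxybenzyloxy)prop-1-ene | C/C=C\OCc1ccc(OC)cc1 | intermediate
18 | 1,2-dibromo-1-(4-methoxybenzyloxy)propane | CC(Br)C(Br)OCc1ccc(OC)cc1 | intermediate
19 | (Z)-2-bromo-1-(4-methoxybenzyloxy)prop-1-ene (bromine cis to oxygen) | C/C(Br)=C/OCc1ccc(OC)cc1 | intermediate
20 | [1-(4-methoxybenzyloxy)prop-1-en-2-yl]lithium, lithium cis to oxygen | C/C([Li])=C/OCc1ccc(OC)cc1 | intermediate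
21 | (3R,4R)-3-allyl-2-methoxy-1-[(Z)-1-(4-methoxybenzyloxy)prop-1-en-2-yl]-3,4-dimethyl-2-vinylcyclohexan-1-ol, C1 and C2 epimers | C[C@@H]1CCC(O)(/C(C)=C\OCc2ccc(OC)cc2)C(OC)(C=C)[C@]1(C)CC=C | intermediate
22 | potassium alkoxide of 21 | C[C@@H]1CCC(O[K])(/C(C)=C\OCc2ccc(OC)cc2)C(OC)(C=C)[C@]1(C)CC=C | intermediate
23 | potassium enolate of the ten-membered ring (C5 enolate towards C4, C10 methyl enol ether towards C1) | C[C@@H]1CCC(O[K])=C(C)C(OCc2ccc(OC)cc2)CC=C(OC)[C@]1(C)CC=C | intermediate
24 | (7R,8R)-7-allyl-6-methoxy-3-(4-methoxybenzyloxy)-2,2,7,8-tetramethylcyclodec-5-en-1-one, C3 epimers and both alkene geometries | C[C@@H]1CCC(=O)C(C)(C)C(OCc2ccc(OC)cc2)CC=C(OC)[C@]1(C)CC=C | intermediate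
25 | (3aS,5R,6R,8aS)-5-allyl-8a-hydroxy-2-(4-methoxybenzyloxy)-1,1,5,6-tetramethyloctahydroazulen-4(1H)-one, both C2 epimers (C2 here is C3 of the target numbering) | C[C@@H]1CC[C@]2(O)[C@H](CC(OCc3ccc(OC)cc3)C2(C)C)C(=O)[C@]1(C)CC=C | intermediate
26 | as 25 with the C9 chain CH2CHO | C[C@@H]1CC[C@]2(O)[C@H](CC(OCc3ccc(OC)cc3)C2(C)C)C(=O)[C@]1(C)CC=O | intermediate
27 | as 25 with the C9 chain CH2CH2OH | C[C@@H]1CC[C@]2(O)[C@H](CC(OCc3ccc(OC)cc3)C2(C)C)C(=O)[C@]1(C)CCO | intermediate
28 | as 25 with the C9 chain CH2CH2I | C[C@@H]1CC[C@]2(O)[C@H](CC(OCc3ccc(OC)cc3)C2(C)C)C(=O)[C@]1(C)CCI | intermediate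
29 | (3aS,5R,6R,8aS)-2,8a-dihydroxy-5-(2-iodoethyl)-1,1,5,6-tetramethyloctahydroazulen-4(1H)-one, both C2 epimers | C[C@@H]1CC[C@]2(O)[C@H](CC(O)C2(C)C)C(=O)[C@]1(C)CCI | intermediate
30 | (3aS,5R,6R,8aS)-8a-hydroxy-5-(2-iodoethyl)-1,1,5,6-tetramethylhexahydroazulene-2,4(1H,3H)-dione | C[C@@H]1CC[C@]2(O)[C@H](CC(=O)C2(C)C)C(=O)[C@]1(C)CCI | intermediate
31 | (2S,3aS,5R,6R,8aS)-2,8a-dihydroxy-5-(2-iodoethyl)-1,1,5,6-tetramethyloctahydroazulen-4(1H)-one | C[C@@H]1CC[C@]2(O)[C@H](C[C@H](O)C2(C)C)C(=O)[C@]1(C)CCI | intermediate
32 | 4-bromofuran-2(5H)-one | BrC1=CC(=O)OC1 | starting material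
33 | (2S,3aS,5R,6R,8aS)-2,8a-dihydroxy-1,1,5,6-tetramethyl-5-[2-(5-oxo-2,5-dihydrofuran-3-yl)ethyl]octahydroazulen-4(1H)-one, CNP0077405.3 | C[C@@H]1CC[C@]2(O)[C@H](C[C@H](O)C2(C)C)C(=O)[C@]1(C)CCC1=CC(=O)OC1 | target

**Step count and risks**

Total: 22 steps. Longest linear sequence: 19 steps (steps 1 to 9 and 13 to 22); steps 10 to 12 make the three-step side branch to bromide 19.

Steps most likely to fail:

1. Step 15. The closure may take the other face of the C5 carbonyl (hydroxyl anti to the C9 chain), the two C3 epimers of 24 may differ in facial preference, or the ketol may suffer retro-aldol cleavage or dehydration during C1 equilibration. Fallback: the open Lewis-acid transition state is replaced by a closed, metal-chelated one. Starting from 24, N-bromosuccinimide in THF–H2O with NaHCO3 at 0 °C should convert the enol ether regiospecifically into the C1-bromo 5,10-diketone F1. SmI2 (divalent samarium, 2.2 equiv) in THF at −78 °C should then generate the trivalent samarium enolate at C10/C1 only, and an intramolecular samarium Reformatsky addition to C5 through a six-membered chelate holds the C5 oxygen syn to C10, which is the trans ring fusion. This returns to the route at 25.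

2. Step 14. The beta-alkoxy potassium enolate 23 may lose 4-methoxybenzyl oxide before it is methylated, the rearrangement may need a temperature at which this elimination is fast, or methylation may go on oxygen or a second time at C6. Fallback: the free enolate is avoided until −78 °C by a neutral siloxy-Cope rearrangement. Starting from 21, N-(trimethylsilyl)imidazole should give the trimethylsilyl ether F2. Heating in decalin at about 200 °C in base-washed glass should give the ten-membered bis-enol ether F3 (silyl enol ether C5=C4, methyl enol ether C10=C1). MeLi in THF at 0 °C should release the lithium enolate F4, which is less prone to elimination than the potassium enolate, and MeI at −78 °C returns to the route at 24.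

3. Step 22. The bromobutenolide may be reduced or homocoupled, the iodide may be hydrodehalogenated, or cross-selectivity may be poor in the presence of two free hydroxyls. Fallback: a palladium-catalysed Negishi coupling of a preformed organozinc. Starting from 31, TMSOTf and 2,6-lutidine should give the bis(trimethylsilyl) ether F5. Zn dust with LiCl in THF at 40 °C should insert to give the alkylzinc iodide F6, which tolerates the hindered ketone. Coupling with 32 under Pd(PPh3)4 (zerovalent palladium) in THF should give the bis(trimethylsilyl) ether of the target F7, and dilute HCl in THF removes both silyl groups and returns to the route at 33.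

**Further compounds**

F1 | step 15 | C1-bromo 5,10-diketone of the ten-membered ring (C3 4-methoxybenzyl ether, C9 allyl) | C[C@@H]1CCC(=O)C(C)(C)C(OCc2ccc(OC)cc2)CC(Br)C(=O)[C@]1(C)CC=C
F2 | step 14 | trimethylsilyl ether of carbinol 21 | C[C@@H]1CCC(O[Si](C)(C)C)(/C(C)=C\OCc2ccc(OC)cc2)C(OC)(C=C)[C@]1(C)CC=C
F3 | step 14 | ten-membered bis-enol ether (C5 trimethylsilyl enol ether towards C4, C10 methyl enol ether towards C1) | C[C@@H]1CCC(O[Si](C)(C)C)=C(C)C(OCc2ccc(OC)cc2)CC=C(OC)[C@]1(C)CC=C
F4 | step 14 | lithium enolate of the ten-membered ring | C[C@@H]1CCC(O[Li])=C(C)C(OCc2ccc(OC)cc2)CC=C(OC)[C@]1(C)CC=C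
F5 | step 22 | bis(trimethylsilyl) ether of 31 | C[C@@H]1CC[C@]2(O[Si](C)(C)C)[C@H](C[C@H](O[Si](C)(C)C)C2(C)C)C(=O)[C@]1(C)CCI
F6 | step 22 | alkylzinc iodide from F5 | C[C@@H]1CC[C@]2(O[Si](C)(C)C)[C@H](C[C@H](O[Si](C)(C)C)C2(C)C)C(=O)[C@]1(C)CC[Zn]I
F7 | step 22 | bis(trimethylsilyl) ether of the target | C[C@@H]1CC[C@]2(O[Si](C)(C)C)[C@H](C[C@H](O[Si](C)(C)C)C2(C)C)C(=O)[C@]1(C)CCC1=CC(=O)OC1
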